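**Retrosynthetic overview**
1. Target 34 ⇒ C5 ketone masked as a 1,3-dithiane and α-methylene lactone masked as its Me2NH adduct; the ten-membered carbocycle is opened at C8–C9 (ring-closing metathesis of a C10 vinyl carbinol with a C6 allyl group, then alkene reduction).
2. The metathesis diene ⇒ Barbier allylation (C3a–C4 bond) joining west fragment 16 (5-substituted 3-(bromomethyl)butenolide already carrying the side-chain ester) and east fragment 26 (2-formyl-1,3-dithiane); it sets C3a and C4 from C11a and creates the α-methylene lactone.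
3. 16 ⇒ D-tartrate acetonide 4 (C11, C11a), chelate-controlled MeMgBr addition to a vinyl ketone (C10), Morita–Baylis–Hillman reaction, lactonisation and SN2′ bromination; acid 3 ⇒ ethyl but-2-ynoate by carbocupration.
4. 26 ⇒ Evans allylation (C6), dithioacetalisation, formylation.
5. Ring order: the γ-lactone first (step 9, carried as a butenolide), the ten-membered carbocycle last (step 20).

Assumption: locants follow cyclodeca[b]furan numbering (O1, C2=O, C3, C3a, C4–C11, C11a); the SMILES is read as (3aS,4S,6S,10R,11S,11aR) with a 2E ester.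

**Route**

Step 1
Reactants: 1 ethyl but-2-ynoate
Product: 2 ethyl (2E)-3-methylpent-2-enoate
Conditions: Et2CuLi (from EtLi and CuI), THF, −78 °C; MeOH, −78 °C; aq. NH4Cl
Reagents that add atoms: lithium diethylcuprate [Li+].CC[Cu-]CC
Why: Syn-carbocupration (conjugate addition) of the ynoate puts Et cis to the new H, so protonation at −78 °C gives the 2E enoate.

Step 2
Reactants: 2 ethyl (2E)-3-methylpent-2-enoate
Product: 3 (2E)-3-methylpent-2-enoic acid
Conditions: LiOH·H2O, THF/MeOH/H2O, rt; then 1 M HCl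
Reagents that add atoms: lithium hydroxide [Li+].[OH-]
Why: Saponification of the ethyl ester leaves the trisubstituted alkene geometry untouched.

Step 3
Reactants: 4 dimethyl (4S,5S)-2,2-dimethyl-1,3-dioxolane-4,5-dicarboxylate
Product: 5 (4S,5S)-N4,N5-dimethoxy-N4,N5,2,2-tetramethyl-1,3-dioxolane-4,5-dicarboxamide
Conditions: MeNHOMe·HCl, iPrMgCl, THF, −20 → 0 °C
Reagents that add atoms: N,O-dimethylhydroxylamine hydrochloride CNOC.Cl
Why: Weinreb amide formation by aminolysis of both esters with the magnesium amide; the trans-dioxolane centres (future C11 and C11a, from D-tartaric acid) are the thermodynamic arrangement and are not epimerised.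

Step 4
Reactants: 5 (4S,5S)-N4,N5-dimethoxy-N4,N5,2,2-tetramethyl-1,3-dioxolane-4,5-dicarboxamide
Product: 6 (4S,5S)-N-methoxy-N,2,2-trimethyl-5-(prop-2-enoyl)-1,3-dioxolane-4-carboxamide
Conditions: CH2=CHMgBr (1.1 equiv), THF, −78 → −40 °C; inverse quench into cold 1 M HCl
Reagents that add atoms: vinylmagnesium bromide C=C[Mg]Br
Why: Grignard addition to a Weinreb amide stops at the chelated tetrahedral intermediate, so one equivalent desymmetrises the C2-symmetric bis-amide, and the acidic quench keeps the liberated amine from adding to the enone.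

Step 5
Reactants: 6 (4S,5S)-N-methoxy-N,2,2-trimethyl-5-(prop-2-enoyl)-1,3-dioxolane-4-carboxamide
Product: 7 (4S,5S)-5-[(2R)-2-hydroxybut-3-en-2-yl]-N-methoxy-N,2,2-trimethyl-1,3-dioxolane-4-carboxamide
Conditions: MeMgBr, Et2O/CH2Cl2, −78 °C; aq. NH4Cl
Reagents that add atoms: methylmagnesium bromide C[Mg]Br
Why: Cram-chelate-controlled 1,2-Grignard addition, in which Mg bridges the ketone and the α-dioxolane oxygen and methyl enters anti to the ring C4 substituent, sets the (R) tertiary carbinol (C10) while the Weinreb amide is inert at −78 °C.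

Step 6
Reactants: 7 (4S,5S)-5-[(2R)-2-hydroxybut-3-en-2-yl]-N-methoxy-N,2,2-trimethyl-1,3-dioxolane-4-carboxamide
Product: 8 (4S,5S)-5-[(2R)-2-hydroxybut-3-en-2-yl]-2,2-dimethyl-1,3-dioxolane-4-carbaldehyde
Conditions: iBu2AlH (2.5 equiv), THF, −78 °C; aq. potassium sodium tartrate
Reagents that add atoms: none
Why: Weinreb amide reduction stops at the chelated hemiaminal aluminate, which releases the aldehyde on work-up without touching any stereocentre.

Step 7
Reactants: 8 (4S,5S)-5-[(2R)-2-hydroxybut-3-en-2-yl]-2,2-dimethyl-1,3-dioxolane-4-carbaldehyde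
Product: 9 methyl 2-{hydroxy[5-((2R)-2-hydroxybut-3-en-2-yl)-2,2-dimethyl-1,3-dioxolan-4-yl]methyl}prop-2-enoate (dioxolane centres as in 8; carbinol epimers)
Conditions: methyl acrylate (excess), DABCO, MeOH (cat.), rt, 3–5 d
Reagents that add atoms: methyl acrylate C=CC(=O)OC
Why: Morita–Baylis–Hillman reaction of the activated α-alkoxy aldehyde installs C3, C2 and the future exocyclic carbon; the new carbinol centre forms unselectively but is erased in step 12.

Step 8
Reactants: 9 methyl 2-{hydroxy[5-((2R)-2-hydroxybut-3-en-2-yl)-2,2-dimethyl-1,3-dioxolan-4-yl]methyl}prop-2-enoate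
Product: 10 methyl 2-{[5-((2R)-2-hydroxybut-3-en-2-yl)-2,2-dimethyl-1,3-dioxolan-4-yl][(triisopropylsilyl)oxy]methyl}prop-2-enoate (dioxolane centres as in 8; epimers)
Conditions: TIPSOTf, 2,6-lutidine, CH2Cl2, −40 → 0 °C
Reagents that add atoms: triisopropylsilyl trifluoromethanesulfonate CC(C)[Si](OS(=O)(=O)C(F)(F)F)(C(C)C)C(C)C
Why: Silyl triflate silylation protects the secondary allylic alcohol as a group that is no leaving group toward DMAP, and the tertiary alcohol is too hindered to react at or below 0 °C.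

Step 9
Reactants: 10 methyl 2-{[5-((2R)-2-hydroxybut-3-en-2-yl)-2,2-dimethyl-1,3-dioxolan-4-yl][(triisopropylsilyl)oxy]methyl}prop-2-enoate
Product: 12 5-[(1S,2R)-1,2-dihydroxy-2-methylbut-3-en-1-yl]-3-methylidene-4-[(triisopropylsilyl)oxy]oxolan-2-one (C5 from D-tartrate; C4 epimers), via triol methyl ester 11 (not isolated)
Conditions: 80% aq. AcOH, 50 °C; then toluene azeotrope
Reagents that add atoms: none
Why: Acetal hydrolysis frees both secondary alcohols and the one γ to the ester closes the five-membered lactone (lactonisation is favoured over the six-membered alternative), which differentiates the C11a oxygen from the C11 hydroxyl.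

Step 10
Reactants: 12 5-[(1S,2R)-1,2-dihydroxy-2-methylbut-3-en-1-yl]-3-methylidene-4-[(triisopropylsilyl)oxy]oxolan-2-one; 3 (2E)-3-methylpent-2-enoic acid
Product: 14 (1S,2R)-2-hydroxy-2-methyl-1-{4-methylidene-5-oxo-3-[(triisopropylsilyl)oxy]oxolan-2-yl}but-3-en-1-yl (2E)-3-methylpent-2-enoate, via mixed anhydride 13 (not isolated)
Conditions: 3, 2,4,6-trichlorobenzoyl chloride, Et3N, THF, rt; then 12, DMAP, toluene, rt
Reagents that add atoms: none
Why: Yamaguchi esterification acylates the only free secondary hydroxyl, the tertiary allylic alcohol being unreactive.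

Step 11
Reactants: 14 (1S,2R)-2-hydroxy-2-methyl-1-{4-methylidene-5-oxo-3-[(triisopropylsilyl)oxy]oxolan-2-yl}but-3-en-1-yl (2E)-3-methylpent-2-enoate
Product: 15 (1S,2R)-2-hydroxy-1-(3-hydroxy-4-methylidene-5-oxooxolan-2-yl)-2-methylbut-3-en-1-yl (2E)-3-methylpent-2-enoate (ring carbinol epimers)
Conditions: HF·pyridine, THF/pyridine, 0 °C → rt
Reagents that add atoms: none
Why: Fluoride-driven desilylation under mildly acidic conditions leaves the lactone and the enoate ester intact.

Step 12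
Reactants: 15 (1S,2R)-2-hydroxy-1-(3-hydroxy-4-methylidene-5-oxooxolan-2-yl)-2-methylbut-3-en-1-yl (2E)-3-methylpent-2-enoate
Product: 16 (1S,2R)-1-[(2R)-4-(bromomethyl)-5-oxo-2,5-dihydrofuran-2-yl]-2-hydroxy-2-methylbut-3-en-1-yl (2E)-3-methylpent-2-enoate
Conditions: CBr4, PPh3, CH2Cl2, 0 °C
Reagents that add atoms: carbon tetrabromide BrC(Br)(Br)Br
Why: Appel bromination of the Baylis–Hillman-type allylic alcohol proceeds with allylic transposition (SN2′) to the conjugated primary bromide, so both carbinol epimers converge and the tertiary alcohol stays untouched.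

Step 13
Reactants: 17 (4R)-4-benzyl-1,3-oxazolidin-2-one
Product: 19 (4R)-4-benzyl-3-propanoyl-1,3-oxazolidin-2-one, via lithium oxazolidinide 18 (not isolated)
Conditions: nBuLi, THF, −78 °C; EtCOCl, −78 → 0 °C
Reagents that add atoms: propanoyl chloride CCC(Cl)=O
Why: N-Acylation of the lithiated Evans auxiliary.

Step 14
Reactants: 19 (4R)-4-benzyl-3-propanoyl-1,3-oxazolidin-2-one
Product: 21 (4R)-4-benzyl-3-[(2S)-2-methylpent-4-enoyl]-1,3-oxazolidin-2-one, via sodium Z-enolate 20 (not isolated)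
Conditions: NaN(SiMe3)2, THF, −78 °C; allyl iodide, −78 → −40 °C
Reagents that add atoms: allyl iodide C=CCI
Why: Evans asymmetric alkylation, in which the chelated Z-enolate is allylated on the face opposite the benzyl group, sets the (S) methyl-bearing centre (C6).

Step 15
Reactants: 21 (4R)-4-benzyl-3-[(2S)-2-methylpent-4-enoyl]-1,3-oxazolidin-2-one
Product: 22 (2S)-2-methylpent-4-en-1-ol
Conditions: LiBH4, MeOH (1 equiv), Et2O, 0 °C
Reagents that add atoms: none
Why: Reductive cleavage of the imide gives the primary alcohol without epimerisation and returns the auxiliary.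

Step 16
Reactants: 22 (2S)-2-methylpent-4-en-1-ol
Product: 23 (2S)-2-methylpent-4-enal
Conditions: Dess–Martin periodinane, NaHCO3, CH2Cl2, 0 °C → rt; used as solution
Reagents that add atoms: none
Why: Buffered Dess–Martin oxidation gives the α-chiral aldehyde without racemisation.

Step 17
Reactants: 23 (2S)-2-methylpent-4-enal
Product: 24 2-[(2S)-pent-4-en-2-yl]-1,3-dithiane
Conditions: HS(CH2)3SH, BF3·OEt2, CH2Cl2, −20 → 0 °C
Reagents that add atoms: propane-1,3-dithiol SCCCS
Why: Lewis-acid-catalysed dithioacetalisation masks the future C5 ketone carbon, and the low temperature avoids enolisation of the adjacent stereocentre.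

Step 18
Reactants: 24 2-[(2S)-pent-4-en-2-yl]-1,3-dithiane
Product: 26 2-[(2S)-pent-4-en-2-yl]-1,3-dithiane-2-carbaldehyde, via 2-lithiodithiane 25 (not isolated)
Conditions: tBuLi, THF/HMPA, −78 °C; DMF, −78 → 0 °C; aq. NH4Cl
Reagents that add atoms: N,N-dimethylformamide CN(C)C=O
Why: Corey–Seebach umpolung followed by formylation with DMF gives a non-enolisable α-keto-aldehyde equivalent.

Step 19
Reactants: 16 (1S,2R)-1-[(2R)-4-(bromomethyl)-5-oxo-2,5-dihydrofuran-2-yl]-2-hydroxy-2-methylbut-3-en-1-yl (2E)-3-methylpent-2-enoate; 26 2-[(2S)-pent-4-en-2-yl]-1,3-dithiane-2-carbaldehyde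
Product: 29 (1S,2R)-1-[(2R,3S)-4-[(dimethylamino)methyl]-3-{(S)-hydroxy[2-((2S)-pent-4-en-2-yl)-1,3-dithian-2-yl]methyl}-5-oxooxolan-2-yl]-2-hydroxy-2-methylbut-3-en-1-yl (2E)-3-methylpent-2-enoate (C4 epimers), via allylindium bromide 27 (not isolated), via Barbier adduct 28 (not isolated)
Conditions: In (indium powder), THF/H2O (3:1), rt; then Me2NH (40% aq.), rt
Reagents that add atoms: dimethylamine CNC
Why: Barbier-type allylation, in which the allylindium attacks the aldehyde through its γ-carbon anti to the C5 side chain of the butenolide via a chair transition state (trans lactone, anti adduct), sets C3a and C4 and forms the α-methylene lactone, which is masked in the same flask by aza-Michael addition.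

Step 20
Reactants: 29 (1S,2R)-1-[(2R,3S)-4-[(dimethylamino)methyl]-3-{(S)-hydroxy[2-((2S)-pent-4-en-2-yl)-1,3-dithian-2-yl]methyl}-5-oxooxolan-2-yl]-2-hydroxy-2-methylbut-3-en-1-yl (2E)-3-methylpent-2-enoate
Product: 30 (3aS,4S,6S,10R,11S,11aR)-3-[(dimethylamino)methyl]-4,10-dihydroxy-6,10-dimethyl-2-oxo-3,3a,4,6,7,10,11,11a-octahydro-2H-spiro[cyclodeca[b]furan-5,2'-[1,3]dithian]-11-yl (2E)-3-methylpent-2-enoate (8,9-alkene E/Z; C3 epimers)
Conditions: TsOH·H2O (1.0 equiv), second-generation Hoveyda–Grubbs catalyst (15 mol %), ClCH2CH2Cl (1 mM), 60 °C; NaHCO3 wash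
Reagents that add atoms: none
Why: Ring-closing metathesis of the allyl group onto the vinyl carbinol closes the ten-membered carbocycle with loss of ethene, the amine being protonated so it cannot bind Ru and the alkene geometry being irrelevant.

Step 21
Reactants: 30 (3aS,4S,6S,10R,11S,11aR)-3-[(dimethylamino)methyl]-4,10-dihydroxy-6,10-dimethyl-2-oxo-3,3a,4,6,7,10,11,11a-octahydro-2H-spiro[cyclodeca[b]furan-5,2'-[1,3]dithian]-11-yl (2E)-3-methylpent-2-enoate
Product: 31 (3aS,4S,6S,10R,11S,11aR)-3-[(dimethylamino)methyl]-4,10-dihydroxy-6,10-dimethyl-2-oxodecahydro-2H-spiro[cyclodeca[b]furan-5,2'-[1,3]dithian]-11-yl (2E)-3-methylpent-2-enoate (C3 epimers)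
Conditions: 2-nitrobenzenesulfonylhydrazide, Et3N, CH2Cl2, rt (repeated charges)
Reagents that add atoms: none
Why: Diimide reduction saturates only the isolated disubstituted ring alkene and leaves the trisubstituted conjugated enoate and the sulfur groups alone.

Step 22
Reactants: 31 (3aS,4S,6S,10R,11S,11aR)-3-[(dimethylamino)methyl]-4,10-dihydroxy-6,10-dimethyl-2-oxodecahydro-2H-spiro[cyclodeca[b]furan-5,2'-[1,3]dithian]-11-yl (2E)-3-methylpent-2-enoate
Product: 33 (3aS,4S,6S,10R,11S,11aR)-4,10-dihydroxy-6,10-dimethyl-3-methylidene-2-oxodecahydro-2H-spiro[cyclodeca[b]furan-5,2'-[1,3]dithian]-11-yl (2E)-3-methylpent-2-enoate, via trimethylammonium iodide 32 (not isolated)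
Conditions: MeI, THF, rt; then aq. NaHCO3, EtOAc, rt
Reagents that add atoms: none
Why: N-Quaternisation followed by Hofmann-type (E1cB) elimination regenerates the α-methylene lactone.

Step 23
Reactants: 33 (3aS,4S,6S,10R,11S,11aR)-4,10-dihydroxy-6,10-dimethyl-3-methylidene-2-oxodecahydro-2H-spiro[cyclodeca[b]furan-5,2'-[1,3]dithian]-11-yl (2E)-3-methylpent-2-enoate
Product: 34 (3aS,4S,6S,10R,11S,11aR)-4,10-dihydroxy-6,10-dimethyl-3-methylidene-2,5-dioxododecahydrocyclodeca[b]furan-11-yl (2E)-3-methylpent-2-enoate (target)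
Conditions: PhI(OCOCF3)2, MeCN/H2O (9:1), 0 °C, 10 min
Reagents that add atoms: water O
Why: Oxidative dithiane hydrolysis with the hypervalent iodine reagent releases the C5 ketone next to the free C4 hydroxyl without touching a stereocentre.

**Compound list**
1 | ethyl but-2-ynoate | CCOC(=O)C#CC | starting material
2 | ethyl (2E)-3-methylpent-2-enoate | CCOC(=O)/C=C(\C)CC | intermediate
3 | (2E)-3-methylpent-2-enoic acid | OC(=O)/C=C(\C)CC | intermediate
4 | dimethyl (4S,5S)-2,2-dimethyl-1,3-dioxolane-4,5-dicarboxylate (D-tartrate acetonide) | COC(=O)[C@H]1OC(C)(C)O[C@@H]1C(=O)OC | starting material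
5 | (4S,5S)-N4,N5-dimethoxy-N4,N5,2,2-tetramethyl-1,3-dioxolane-4,5-dicarboxamide | CON(C)C(=O)[C@H]1OC(C)(C)O[C@@H]1C(=O)N(C)OC | intermediate
6 | (4S,5S)-N-methoxy-N,2,2-trimethyl-5-(prop-2-enoyl)-1,3-dioxolane-4-carboxamide | C=CC(=O)[C@H]1OC(C)(C)O[C@@H]1C(=O)N(C)OC | intermediate
7 | (4S,5S)-5-[(2R)-2-hydroxybut-3-en-2-yl]-N-methoxy-N,2,2-trimethyl-1,3-dioxolane-4-carboxamide | C=C[C@@](C)(O)[C@H]1OC(C)(C)O[C@@H]1C(=O)N(C)OC | intermediate
8 | (4S,5S)-5-[(2R)-2-hydroxybut-3-en-2-yl]-2,2-dimethyl-1,3-dioxolane-4-carbaldehyde | C=C[C@@](C)(O)[C@H]1OC(C)(C)O[C@@H]1C=O | intermediate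
9 | Morita–Baylis–Hillman adduct of 8 with methyl acrylate (dioxolane centres as in 8; carbinol epimers) | C=C[C@@](C)(O)[C@H]1OC(C)(C)O[C@@H]1C(O)C(=C)C(=O)OC | intermediate
10 | triisopropylsilyl ether of 9 | C=C[C@@](C)(O)[C@H]1OC(C)(C)O[C@@H]1C(O[Si](C(C)C)(C(C)C)C(C)C)C(=C)C(=O)OC | intermediate
11 | triol methyl ester from acetonide cleavage of 10 (not isolated) | C=C[C@@](C)(O)[C@@H](O)[C@H](O)C(O[Si](C(C)C)(C(C)C)C(C)C)C(=C)C(=O)OC | intermediate
12 | 5-[(1S,2R)-1,2-dihydroxy-2-methylbut-3-en-1-yl]-3-methylidene-4-[(triisopropylsilyl)oxy]oxolan-2-one | C=C[C@@](C)(O)[C@@H](O)[C@@H]1OC(=O)C(=C)C1O[Si](C(C)C)(C(C)C)C(C)C | intermediate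
13 | (2E)-3-methylpent-2-enoic 2,4,6-trichlorobenzoic anhydride (not isolated) | O=C(OC(=O)/C=C(\C)CC)c1c(Cl)cc(Cl)cc1Cl | intermediate
14 | (1S,2R)-2-hydroxy-2-methyl-1-{4-methylidene-5-oxo-3-[(triisopropylsilyl)oxy]oxolan-2-yl}but-3-en-1-yl (2E)-3-methylpent-2-enoate | C=C[C@@](C)(O)[C@@H](OC(=O)/C=C(\C)CC)[C@@H]1OC(=O)C(=C)C1O[Si](C(C)C)(C(C)C)C(C)C | intermediate
15 | (1S,2R)-2-hydroxy-1-(3-hydroxy-4-methylidene-5-oxooxolan-2-yl)-2-methylbut-3-en-1-yl (2E)-3-methylpent-2-enoate | C=C[C@@](C)(O)[C@@H](OC(=O)/C=C(\C)CC)[C@@H]1OC(=O)C(=C)C1O | intermediate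
16 | (1S,2R)-1-[(2R)-4-(bromomethyl)-5-oxo-2,5-dihydrofuran-2-yl]-2-hydroxy-2-methylbut-3-en-1-yl (2E)-3-methylpent-2-enoate (west fragment) | C=C[C@@](C)(O)[C@@H](OC(=O)/C=C(\C)CC)[C@@H]1OC(=O)C(CBr)=C1 | intermediate
17 | (4R)-4-benzyl-1,3-oxazolidin-2-one | O=C1N[C@H](Cc2ccccc2)CO1 | starting material
18 | lithium (4R)-4-benzyl-2-oxo-1,3-oxazolidin-3-ide (not isolated) | [Li]N1[C@H](Cc2ccccc2)COC1=O | intermediate
19 | (4R)-4-benzyl-3-propanoyl-1,3-oxazolidin-2-one | CCC(=O)N1[C@H](Cc2ccccc2)COC1=O | intermediate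
20 | sodium Z-enolate of 19 (not isolated) | C/C=C(\O[Na])N1[C@H](Cc2ccccc2)COC1=O | intermediate
21 | (4R)-4-benzyl-3-[(2S)-2-methylpent-4-enoyl]-1,3-oxazolidin-2-one | C=CC[C@H](C)C(=O)N1[C@H](Cc2ccccc2)COC1=O | intermediate
22 | (2S)-2-methylpent-4-en-1-ol | C=CC[C@H](C)CO | intermediate
23 | (2S)-2-methylpent-4-enal | C=CC[C@H](C)C=O | intermediate
24 | 2-[(2S)-pent-4-en-2-yl]-1,3-dithiane | C=CC[C@H](C)C1SCCCS1 | intermediate
25 | 2-lithio-2-[(2S)-pent-4-en-2-yl]-1,3-dithiane (not isolated) | C=CC[C@H](C)C1([Li])SCCCS1 | intermediate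
26 | 2-[(2S)-pent-4-en-2-yl]-1,3-dithiane-2-carbaldehyde (east fragment) | C=CC[C@H](C)C1(C=O)SCCCS1 | intermediate
27 | allylindium intermediate from 16, formulated as the dibromoindium species (not isolated) | C=C[C@@](C)(O)[C@@H](OC(=O)/C=C(\C)CC)[C@@H]1OC(=O)C(C[In](Br)Br)=C1 | intermediate
28 | Barbier adduct: (1S,2R)-2-hydroxy-1-[(2R,3S)-3-{(S)-hydroxy[2-((2S)-pent-4-en-2-yl)-1,3-dithian-2-yl]methyl}-4-methylidene-5-oxooxolan-2-yl]-2-methylbut-3-en-1-yl (2E)-3-methylpent-2-enoate (not isolated) | C=C1C(=O)O[C@@H]([C@H](OC(=O)/C=C(\C)CC)[C@](C)(O)C=C)[C@@H]1[C@H](O)C2(SCCCS2)[C@@H](C)CC=C | intermediate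
29 | Me2NH adduct of 28 (4-[(dimethylamino)methyl]oxolanone; C4 epimers) | CN(C)CC1C(=O)O[C@@H]([C@H](OC(=O)/C=C(\C)CC)[C@](C)(O)C=C)[C@@H]1[C@H](O)C2(SCCCS2)[C@@H](C)CC=C | intermediate
30 | ten-membered ring-closing metathesis product (8,9-alkene E/Z; 3-[(dimethylamino)methyl]; spiro-dithiane at C5) | CN(C)CC1C(=O)O[C@@H]2[C@@H]1[C@H](O)C3(SCCCS3)[C@@H](C)CC=C[C@@](C)(O)[C@H]2OC(=O)/C=C(\C)CC | intermediate
31 | saturated macrocycle (3-[(dimethylamino)methyl]; spiro-dithiane at C5) | CN(C)CC1C(=O)O[C@@H]2[C@@H]1[C@H](O)C3(SCCCS3)[C@@H](C)CCC[C@@](C)(O)[C@H]2OC(=O)/C=C(\C)CC | intermediate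
32 | trimethylammonium iodide of 31 (not isolated) | C[N+](C)(C)CC1C(=O)O[C@@H]2[C@@H]1[C@H](O)C3(SCCCS3)[C@@H](C)CCC[C@@](C)(O)[C@H]2OC(=O)/C=C(\C)CC.[I-] | intermediate
33 | (3aS,4S,6S,10R,11S,11aR)-4,10-dihydroxy-6,10-dimethyl-3-methylidene-2-oxodecahydro-2H-spiro[cyclodeca[b]furan-5,2'-[1,3]dithian]-11-yl (2E)-3-methylpent-2-enoate | C=C1C(=O)O[C@@H]2[C@@H]1[C@H](O)C3(SCCCS3)[C@@H](C)CCC[C@@](C)(O)[C@H]2OC(=O)/C=C(\C)CC | intermediate
34 | (3aS,4S,6S,10R,11S,11aR)-4,10-dihydroxy-6,10-dimethyl-3-methylidene-2,5-dioxododecahydrocyclodeca[b]furan-11-yl (2E)-3-methylpent-2-enoate (CNP0197047.1) | C=C1C(=O)O[C@@H]2[C@@H]1[C@H](O)C(=O)[C@@H](C)CCC[C@@](C)(O)[C@H]2OC(=O)/C=C(\C)CC | target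

**Totals**
Total step count: 23.
Longest linear sequence: 15 steps (4 → 34, steps 3–12 and 19–23). The east branch (steps 13–18) and the acid branch (steps 1–2) run in parallel.

**Three steps most likely to fail, with fallbacks**

Risk 1, step 20: a ten-membered ring is closed by metathesis onto a hindered vinyl carbinol, so ring strain and oligomerisation may win. The fallback sets out from 16 and 26 and comes back at 30; it exchanges the two C–C bond formations. Cross-metathesis of the vinyl carbinol of 16 with the allyl group of 26 (3 equiv of 26, second-generation Hoveyda–Grubbs catalyst, CH2Cl2, 40 °C) gives the E-configured bromo aldehyde F1. Intramolecular Barbier allylation of it under high dilution (Zn, THF/aq. NH4Cl, or CrCl2 in THF) closes the ring at C3a–C4, with the E-alkene pre-organising the chain, and gives the macrocyclic dienyl lactone F2. Me2NH in THF then gives 30 as its E isomer, which continues with step 21.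

Risk 2, step 5: the methyl addition to enone 6 may follow Felkin rather than chelate control and give mainly the C10 epimer, or may add 1,4. The fallback sets out from 5 and comes back at 7; it exchanges the two carbonyl additions. MeMgBr (1.1 equiv, THF, −78 °C) on 5 gives the methyl ketone F3, and CH2=CHMgBr is then added to it. The facial preference that disfavoured 7 from 6 now favours it, and no enone is handled.

Risk 3, step 7: the amine-catalysed Morita–Baylis–Hillman reaction may stall on this hindered aldehyde. The fallback sets out from 8 and comes back at 9; it replaces the catalytic coupling by an aldol addition and selenoxide elimination. The lithium enolate of methyl 2-(phenylselanyl)propanoate (LDA, THF, −78 °C) adds to 8 to give the α-seleno aldol F4. H2O2/pyridine (CH2Cl2, 0 °C) oxidises the selenide, and syn-elimination toward the methyl group gives 9.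

**Further compounds**
F1 | step 20 | (1S,2R,3E,6S)-1-[(2R)-4-(bromomethyl)-5-oxo-2,5-dihydrofuran-2-yl]-6-(2-formyl-1,3-dithian-2-yl)-2-hydroxy-2-methylhept-3-en-1-yl (2E)-3-methylpent-2-enoate | O=CC1(SCCCS1)[C@@H](C)C/C=C/[C@@](C)(O)[C@@H](OC(=O)/C=C(\C)CC)[C@@H]2OC(=O)C(CBr)=C2
F2 | step 20 | (3aS,4S,6S,8E,10R,11S,11aR)-4,10-dihydroxy-6,10-dimethyl-3-methylidene-2-oxo-3,3a,4,6,7,10,11,11a-octahydro-2H-spiro[cyclodeca[b]furan-5,2'-[1,3]dithian]-11-yl (2E)-3-methylpent-2-enoate | C=C1C(=O)O[C@@H]2[C@@H]1[C@H](O)C3(SCCCS3)[C@@H](C)C/C=C/[C@@](C)(O)[C@H]2OC(=O)/C=C(\C)CC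
F3 | step 5 | (4S,5S)-5-acetyl-N-methoxy-N,2,2-trimethyl-1,3-dioxolane-4-carboxamide | CC(=O)[C@H]1OC(C)(C)O[C@@H]1C(=O)N(C)OC
F4 | step 7 | methyl 3-hydroxy-3-[5-((2R)-2-hydroxybut-3-en-2-yl)-2,2-dimethyl-1,3-dioxolan-4-yl]-2-methyl-2-(phenylselanyl)propanoate (dioxolane centres as in 8; diastereomer mixture) | C=C[C@@](C)(O)[C@H]1OC(C)(C)O[C@@H]1C(O)C(C)([Se]c2ccccc2)C(=O)OC
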